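All runs were generated by integration for an exercise; noise was put on by code.

How much of the electrophile has reacted when the dose ends, and how much of the unused nucleophile is still free?

* part of the electrophile that has reacted at 3.0 h
* share of the unused nucleophile that is free and not bound as protonated nucleophile, at 3.0 h

the same everywhere: electrophile 0.020 M (fed, over 3.0 h); gas 1.7 mM (held)
- epsilon: free base 0.030 M; the very flask that is asked about, followed so far; the fed solution adds 1.0 times the starting volume
- zeta: free base 0.020 M; run made earlier; the fed solution adds 1.0 times the starting volume
- flask: free base 0.0300 M; the fed solution adds 1.0 times the starting volume; time 3.0 h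

- epsilon (time / min: electrophile / %, target / %): 5.00: 2.9, 0.8; 15.0: 8.3, 0; 25.0: 14.1, 0.7; 40.0: 23.3, 0.8; 50.0: 26.0, 1.1; 80.0: 41.4, 3.1; 90.0: 47.7, 4.2
- zeta (time / h: electrophile / %, target / %): 0.417: 13.5, 0.3; 0.833: 25.1, 0; 1.33: 40.7, 3.7; 1.50: 45.2, 3.9; 2.00: 59.5, 7.0; 2.50: 70.2, 10.3; 3.00: 82.2, 15.8

(readings scatter by 1 percentage point)

- charges are per starting volume, the dose included; the dosed solution carries all of it
- the numbers in the tables scatter with a standard deviation of 1 percentage point
- at the start none of the gas is in solution
- percentages count the whole charge, also what has not yet gone in
- the earlier runs do not show how much of nucleophile is bound; that part of a forecast is a guess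

Where does the electrophile end up? I expect it to keep reacting after the dose, so what matters is how fast it goes.

Which reading shows that? Zeta's last electrophile reading, because at the end of the dose the whole charge is in, so the missing part has reacted: 17.8%.

What law do you assume? If the held gas keeps the nucleophile steady, the electrophile is lost pseudo-first-order. The amount present grows in step with time, so to a first approximation the part reacted is the constant times time squared, over twice the dosing time. Hence the dose constant, twice the part reacted at the end of the dose divided by the dosing time, is 0.119 h⁻¹. Its half-life of 5.84 h is longer than the dose, and zeta's electrophile reading still stands at 82.2% when the dose ends.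

But zeta has less base than this flask. Does that spoil the transfer? Zeta's constant gives 4.45% at 90.0 min, and epsilon, this flask so far, reads 4.2% of target there. With a scatter of 1 percentage point, I see no sign of the base, so I commit to 17.8% for the flask. For the free share I have no reckoning of my own, since the runs do not show binding.

The forecast gave 16% reacted, below my figure, and 89% free, holding that “the rate barely depends on base”.

The flask gives 18.4% reacted and 90.4% free. The association of nucleophile with acid set free makes no difference to the reacted part.

    electrophile + nucleophile → acid set free + target (k = 1.30 M⁻¹ min⁻¹)
    nucleophile + acid set free ⇌ protonated nucleophile, settled at all times (K = 1.20 × 10⁶ M⁻¹)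
    acid set free + free base ⇌ salt of the base, settled at all times (K = 1.30 × 10⁶ M⁻¹)
    electrophile + target → side product (k = 0.150 M⁻¹ min⁻¹)
    gas ⇌ nucleophile, rate k5*(csat - [nucleophile]) (kL = 1.70 min⁻¹)

At 1.50 h the dose constant gives 4.45%, and the flask has used 4.73%.

The constant contains no charge of electrophile, so for the neighbour flask with 0.0080 M of electrophile and the same dosing time it gives 17.8%. The computed neighbour flask reacts 17.8%.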